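**Retrosynthetic overview**
- The target (filixic acid ABB) is a butyrylphloroglucinol core whose two free ring carbons each carry a CH2 bridge, one to C6 of acetylfilicinic acid and one to C6 of butyrylfilicinic acid.
- Each bridge is cut at the arene–CH2 bond: an intermolecular Michael addition of the phloroglucinol carbon to a 6-methylene triketone. That acceptor is released from a Mannich base of the acylfilicinic acid, whose C6–CH2 bond comes from a Mannich reaction.
- The bridges are made one after the other: the acetyl unit first, onto excess butyrylphloroglucinol (giving norflavaspidic acid AB), then the butyryl unit onto the single remaining aromatic C–H.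
- The acylfilicinic acids come from dearomatising gem-dimethylation of the acylphloroglucinols; butyrylphloroglucinol comes from Friedel–Crafts acylation of phloroglucinol.
- No ring is constructed: all three six-membered rings come from phloroglucinol-type aromatics. The two outer rings are dearomatised first (steps 2 and 3); the central ring stays aromatic throughout.

Assumption: the target has no stereocentre and is achiral, so there is no enantiomer to select; all SMILES use the enol tautomer of the given string.

**Route**

Step 1
Reactants: 1 phloroglucinol; 2 butanoyl chloride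
Product: 3 butyrylphloroglucinol
Conditions: AlCl3 (3 equiv), PhNO2/CH2Cl2, 0 → 45 °C; ice/1 M HCl
Reagents that add atoms: none
Why: Friedel–Crafts C-acylation of the very electron-rich triol, in which the first acyl group deactivates the ring so that monoacylation dominates; no stereocentre is formed.

Step 2
Reactants: 3 butyrylphloroglucinol
Product: 4 butyrylfilicinic acid
Conditions: NaOMe (3.5 equiv), MeI (2.2 equiv), MeOH, 0 °C → rt; 1 M HCl
Reagents that add atoms: iodomethane, CI
Why: Dearomatising double C-methylation (phenolate C-alkylation) in which the second methyl enters geminally at the already methylated carbon to give the cross-conjugated enolised triketone, with stoichiometry limiting over-methylation; no stereocentre is formed.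

Step 3
Reactants: 5 2,4,6-trihydroxyacetophenone
Product: 6 acetylfilicinic acid
Conditions: NaOMe (3.5 equiv), MeI (2.2 equiv), MeOH, 0 °C → rt; 1 M HCl
Reagents that add atoms: iodomethane, CI
Why: The same dearomatising geminal C-methylation (phenolate C-alkylation) as in step 2, applied to the acetyl analogue; no stereocentre is formed.

Step 4
Reactants: 6 acetylfilicinic acid
Product: 7 acetylfilicinic acid Mannich base
Conditions: CH2(NMe2)2 (1.1 equiv), CH2Cl2, 0 °C → rt; evaporate, triturate with Et2O
Reagents that add atoms: bis(dimethylamino)methane, CN(C)CN(C)C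
Why: Mannich reaction in which the strongly acidic enol protonates the aminal to release CH2=NMe2+, which is captured by C6, the only free nucleophilic ring carbon, giving an inner ammonium enolate salt that is isolated free of 6; no stereocentre is formed.

Step 5
Reactants: 7 acetylfilicinic acid Mannich base; 3 butyrylphloroglucinol
Product: 9 norflavaspidic acid AB, via acetyl methylene triketone 8 (not isolated)
Conditions: 3 (3 equiv), 1,4-dioxane, 80 °C, N2 sweep; 1 M HCl work-up; excess 3 recovered by chromatography
Reagents that add atoms: none
Why: Thermal retro-aza-Michael loss of Me2NH from 7 gives the doubly activated acceptor 8, to which a free ring carbon of 3 adds in an intermolecular Michael addition followed by rearomatisation, the threefold excess of 3 suppressing a second alkylation; no stereocentre is formed.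

Step 6
Reactants: 4 butyrylfilicinic acid
Product: 10 butyrylfilicinic acid Mannich base
Conditions: CH2(NMe2)2 (1.1 equiv), CH2Cl2, 0 °C → rt; evaporate, triturate with Et2O
Reagents that add atoms: bis(dimethylamino)methane, CN(C)CN(C)C
Why: The same Mannich reaction as in step 4, at the single free C6–H of the butyryl triketone; no stereocentre is formed.

Step 7
Reactants: 10 butyrylfilicinic acid Mannich base; 9 norflavaspidic acid AB
Product: 12 filixic acid ABB, via butanoyl methylene triketone 11 (not isolated)
Conditions: 10 (1.3 equiv), 1,4-dioxane, 80 °C, N2 sweep; 1 M HCl work-up; crystallisation from acetone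
Reagents that add atoms: none
Why: Elimination of Me2NH from 10 gives acceptor 11, which is captured in an intermolecular Michael addition by the only carbon nucleophile left in 9, the aromatic C–H between two hydroxyls, with the acyl groups and the first bridge untouched under these near-neutral conditions; no stereocentre is formed.

**Compound list**
1 | phloroglucinol (benzene-1,3,5-triol) | Oc1cc(O)cc(O)c1 | starting material
2 | butanoyl chloride | CCCC(=O)Cl | starting material
3 | butyrylphloroglucinol, 1-(2,4,6-trihydroxyphenyl)butan-1-one | CCCC(=O)c1c(O)cc(O)cc1O | intermediate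
4 | butyrylfilicinic acid, 2-butanoyl-3,5-dihydroxy-4,4-dimethylcyclohexa-2,5-dien-1-one | CCCC(=O)C1=C(O)C(C)(C)C(O)=CC1=O | intermediate
5 | 2,4,6-trihydroxyacetophenone, 1-(2,4,6-trihydroxyphenyl)ethan-1-one | CC(=O)c1c(O)cc(O)cc1O | starting material
6 | acetylfilicinic acid, 2-acetyl-3,5-dihydroxy-4,4-dimethylcyclohexa-2,5-dien-1-one | CC(=O)C1=C(O)C(C)(C)C(O)=CC1=O | intermediate
7 | acetylfilicinic acid Mannich base, 2-acetyl-6-[(dimethylamino)methyl]-3,5-dihydroxy-4,4-dimethylcyclohexa-2,5-dien-1-one (inner salt, drawn neutral) | CC(=O)C1=C(O)C(C)(C)C(O)=C(CN(C)C)C1=O | intermediate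
8 | acetyl methylene triketone, 2-acetyl-3-hydroxy-4,4-dimethyl-6-methylidenecyclohex-2-ene-1,5-dione | CC(=O)C1=C(O)C(C)(C)C(=O)C(=C)C1=O | intermediate
9 | norflavaspidic acid AB, 2-acetyl-6-[(3-butanoyl-2,4,6-trihydroxyphenyl)methyl]-3,5-dihydroxy-4,4-dimethylcyclohexa-2,5-dien-1-one | CCCC(=O)c1c(O)cc(O)c(CC2=C(O)C(C)(C)C(O)=C(C(C)=O)C2=O)c1O | intermediate
10 | butyrylfilicinic acid Mannich base, 2-butanoyl-6-[(dimethylamino)methyl]-3,5-dihydroxy-4,4-dimethylcyclohexa-2,5-dien-1-one (inner salt, drawn neutral) | CCCC(=O)C1=C(O)C(C)(C)C(O)=C(CN(C)C)C1=O | intermediate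
11 | butanoyl methylene triketone, 2-butanoyl-3-hydroxy-4,4-dimethyl-6-methylidenecyclohex-2-ene-1,5-dione | CCCC(=O)C1=C(O)C(C)(C)C(=O)C(=C)C1=O | intermediate
12 | filixic acid ABB: butyrylphloroglucinol bearing at ring carbon 3 a CH2 link to C6 of acetylfilicinic acid and at ring carbon 5 a CH2 link to C6 of butyrylfilicinic acid; achiral | CCCC(=O)C1=C(O)C(C)(C)C(O)=C(Cc2c(O)c(CC3=C(O)C(C)(C)C(O)=C(C(C)=O)C3=O)c(O)c(C(=O)CCC)c2O)C1=O | target

**Step count**
Total steps: 7. Longest linear sequence: 4 steps (1 → 3 → 4 → 10 → 12, or 5 → 6 → 7 → 9 → 12).

**Three steps most likely to fail**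

Step 2 (the same risk applies to step 3). C-methylation of an acylphloroglucinol with two free ring carbons can give mono-methyl, aromatic 3,5-dimethyl and trimethyl by-products alongside the gem-dimethyl triketone. The fallback sets out from 1 and comes back at 4, and it makes over-methylation structurally impossible. Phloroglucinol 1 is diacetylated (Ac2O, MeSO3H, 80 °C) to 2,4-diacetylphloroglucinol F1. Its one remaining ring carbon can only be methylated geminally (MeI, NaOMe, MeOH), giving 3,5-diacetylfilicinic acid F2. Both acetyl groups are then removed by acid deacylation (85% H2SO4, 80 °C) to give filicinic acid F3. Friedel–Crafts C-acylation of F3 with butanoyl chloride 2 (AlCl3, PhNO2) gives 4.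

Step 5. The acceptor 8 can self-condense with traces of 6 to the methylene-bis dimer, and 3 can be alkylated twice. The fallback sets out from 3 and comes back at 9, with the roles of the partners inverted. Compound 3 (twofold excess) is aminomethylated with bis(dimethylamino)methane in dioxane at rt. The amphoteric mono-Mannich base 1-{3-[(dimethylamino)methyl]-2,4,6-trihydroxyphenyl}butan-1-one F4 is separated from unreacted 3 by extraction into dilute acid. Heating F4 with 6 (1.5 equiv) in dioxane at 90 °C releases ortho-quinone methide F5, and C6 of 6 adds to it in a Michael addition to give 9. Here 6 is only a nucleophile, so it cannot dimerise, and F4 carries a single CH2 handle, so a second bridge cannot form.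

Step 7. Liberated amine at 80 °C can promote retro-Michael exchange of the bridge already present, and 11 can self-condense. The fallback sets out from 9 and comes back at 12. Compound 9 has only one nucleophilic carbon, so bis(dimethylamino)methane (dioxane, rt) gives a single aryl Mannich base F6. Heating F6 with 4 (2 equiv) in dioxane at 80 °C releases ortho-quinone methide F7. This is trapped at C6 of 4 in a Michael addition to give 12; the excess of the cheap nucleophile 4 drives the coupling and no filicinic-derived electrophile is present.

**Further compounds**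
F1 | step 2 | 2,4-diacetylphloroglucinol, 1,1'-(2,4,6-trihydroxy-1,3-phenylene)di(ethan-1-one) | CC(=O)c1c(O)cc(O)c(C(C)=O)c1O
F2 | step 2 | 3,5-diacetylfilicinic acid, 2,4-diacetyl-3,5-dihydroxy-6,6-dimethylcyclohexa-2,4-dien-1-one | CC(=O)C1=C(O)C(C)(C)C(=O)C(C(C)=O)=C1O
F3 | step 2 | filicinic acid, 3,5-dihydroxy-4,4-dimethylcyclohexa-2,5-dien-1-one | CC1(C)C(O)=CC(=O)C=C1O
F4 | step 5 | 1-{3-[(dimethylamino)methyl]-2,4,6-trihydroxyphenyl}butan-1-one | CCCC(=O)c1c(O)cc(O)c(CN(C)C)c1O
F5 | step 5 | ortho-quinone methide, 2-butanoyl-3,5-dihydroxy-6-methylidenecyclohexa-2,4-dien-1-one | CCCC(=O)C1=C(O)C=C(O)C(=C)C1=O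
F6 | step 7 | aryl Mannich base of 9, 2-acetyl-6-({3-butanoyl-5-[(dimethylamino)methyl]-2,4,6-trihydroxyphenyl}methyl)-3,5-dihydroxy-4,4-dimethylcyclohexa-2,5-dien-1-one | CCCC(=O)c1c(O)c(CN(C)C)c(O)c(CC2=C(O)C(C)(C)C(O)=C(C(C)=O)C2=O)c1O
F7 | step 7 | ortho-quinone methide of 9, 2-acetyl-6-[(3-butanoyl-2,4-dihydroxy-5-methylidene-6-oxocyclohexa-1,3-dien-1-yl)methyl]-3,5-dihydroxy-4,4-dimethylcyclohexa-2,5-dien-1-one | CCCC(=O)C1=C(O)C(CC2=C(O)C(C)(C)C(O)=C(C(C)=O)C2=O)=C(O)C(=C)C1=O
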